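**Retrosynthetic overview**

1. Numbering as in 1-benzofuran (ring B: O1, C2, C3, C3a, C7a; ring A: C3a, C4, C5, C6, C7, C7a). Target 15 ⇐ 3a-allyl dienone 14 (burchellin type) by a thermal Cope shift of the allyl group from C3a to C5, the presumed biogenetic step, which sets C5 by suprafacial transfer.
2. 14 ⇐ lactone 11 by closing ring A through the C7–C7a bond: the C7 enolate of the C6 methyl ketone attacks the lactone carbonyl C7a, O1 is released and returns onto C7a, and the C5 ketal loses methanol to give C4=C5.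
3. Enabling feature: the vinylogous ester O1–C7a=C7–C6=O in ring A. C7a is at the carboxylic acid oxidation level and already bound to O1, so ring B is a latent γ-butyrolactone with C7a as its carbonyl, and C7 is the α-carbon of a methyl ketone.
4. 11 ⇐ lactone 5 by Mukaiyama–Michael addition (C3a–C4 bond), allylation anti to the C3 methyl (quaternary C3a) and oxidative ketalisation at C5; 5 ⇐ veratraldehyde by anti-crotylboration, hydroboration and oxidative lactonisation.
5. Ring order: ring B first, as the lactone (step 3); then ring A (step 8), with ring B re-formed on ring A in the same operation.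

Key step: step 8

Remark: 3-methoxybut-3-en-2-one is treated as not purchasable and is made in step 4; the Re-face sense of step 1 is assumed from the accepted chair transition-state model for this catalyst class.

**Route**

Step 1
Reactants: 1 3,4-dimethoxybenzaldehyde; 2 (E)-crotylboronic acid pinacol ester
Product: 3 (1R,2R)-1-(3,4-dimethoxyphenyl)-2-methylbut-3-en-1-ol
Conditions: (R)-3,3'-bis(2,4,6-triisopropylphenyl)-1,1'-binaphthyl-2,2'-diyl hydrogen phosphate (5 mol%), PhMe, 4 Å molecular sieves, −30 °C; aqueous work-up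
Reagents that add atoms: none
Why: Chiral-phosphoric-acid-catalysed crotylboration through a closed chair transition state, in which the (E)-crotyl geometry gives the anti relationship and the (R)-catalyst directs the boronate to the Re face of the aldehyde, so that C1 (R) and C2 (R) are set together.

Step 2
Reactants: 3 (1R,2R)-1-(3,4-dimethoxyphenyl)-2-methylbut-3-en-1-ol
Product: 4 (1R,2R)-1-(3,4-dimethoxyphenyl)-2-methylbutane-1,4-diol
Conditions: 9-borabicyclo[3.3.1]nonane (2.2 equiv), THF, 0 °C to rt; then NaOH aq., H2O2, 0 °C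
Reagents that add atoms: hydrogen peroxide, OO
Why: Anti-Markovnikov hydroboration–oxidation of the terminal alkene should give the primary alcohol without touching the two stereocentres.

Step 3
Reactants: 4 (1R,2R)-1-(3,4-dimethoxyphenyl)-2-methylbutane-1,4-diol
Product: 5 (4R,5R)-5-(3,4-dimethoxyphenyl)-4-methyldihydrofuran-2(3H)-one
Conditions: 2,2,6,6-tetramethylpiperidin-1-oxyl (10 mol%), PhI(OAc)2 (2.5 equiv), CH2Cl2, rt
Reagents that add atoms: none
Why: Oxoammonium oxidation of the primary alcohol, lactol formation with the benzylic hydroxyl and a second oxidation (oxidative lactonisation of a 1,4-diol) should give the trans lactone with both centres intact.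

Step 4
Reactants: 6 3,3-dimethoxybutan-2-one
Product: 7 3-methoxybut-3-en-2-one
Conditions: p-toluenesulfonic acid monohydrate (1 mol%), hydroquinone (trace), neat, 150 °C, slow distillation of MeOH; then fractional distillation
Reagents that add atoms: none
Why: Acid-catalysed elimination of methanol from a ketal to the enol ether, driven by removal of methanol, is the standard entry to α-methoxy enones.

Step 5
Reactants: 5 (4R,5R)-5-(3,4-dimethoxyphenyl)-4-methyldihydrofuran-2(3H)-one; 7 3-methoxybut-3-en-2-one
Product: 9 (3R,4R,5R)-3-[3-(tert-butyldimethylsilyloxy)-2-methoxybut-2-en-1-yl]-5-(3,4-dimethoxyphenyl)-4-methyldihydrofuran-2(3H)-one, via silyl ketene acetal 8 (not isolated)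
Conditions: LiN(iPr)2, THF, −78 °C; tBuMe2SiCl, DMPU; solvent exchange to CH2Cl2; 7, tBuMe2SiOTf (10 mol%), −78 °C
Reagents that add atoms: tert-butyldimethylsilyl chloride, CC(C)(C)[Si](C)(C)Cl
Why: Mukaiyama–Michael addition of the silyl ketene acetal to the α-methoxy enone with silyl transfer should give the enol silyl ether, which masks the ketone for step 6; the new C3 centre (expected mainly trans to the methyl group) and the enol ether geometry are of no consequence because both are erased later.

Step 6
Reactants: 9 (3R,4R,5R)-3-[3-(tert-butyldimethylsilyloxy)-2-methoxybut-2-en-1-yl]-5-(3,4-dimethoxyphenyl)-4-methyldihydrofuran-2(3H)-one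
Product: 10 (3S,4R,5R)-3-allyl-3-[3-(tert-butyldimethylsilyloxy)-2-methoxybut-2-en-1-yl]-5-(3,4-dimethoxyphenyl)-4-methyldihydrofuran-2(3H)-one
Conditions: LiN(iPr)2, THF, −78 °C; allyl bromide, DMPU, −78 to −20 °C; NaHCO3 aq. work-up
Reagents that add atoms: allyl bromide, C=CCBr
Why: Alkylation of the lactone lithium enolate, in which allyl bromide should approach the face anti to the adjacent C4 methyl group (1,2-induction in a β-substituted butyrolactone enolate), so that the quaternary centre carries allyl trans to methyl.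

Step 7
Reactants: 10 (3S,4R,5R)-3-allyl-3-[3-(tert-butyldimethylsilyloxy)-2-methoxybut-2-en-1-yl]-5-(3,4-dimethoxyphenyl)-4-methyldihydrofuran-2(3H)-one
Product: 11 (3S,4R,5R)-3-allyl-3-(2,2-dimethoxy-3-oxobutyl)-5-(3,4-dimethoxyphenyl)-4-methyldihydrofuran-2(3H)-one
Conditions: N-bromosuccinimide (1.05 equiv), NaHCO3, MeOH–CH2Cl2, −78 to 0 °C
Reagents that add atoms: methanol, CO
Why: Positive-halogen oxidation of the enediol diether (as in the bromine oxidation of bis-silyloxyalkenes and the bromoalkoxylation of enol ethers) with methanol capture of the α-alkoxy cation should give the keto ketal whichever enol carbon takes bromine, and at −78 °C the allyl alkene and the arene are far less nucleophilic than the doubly oxygenated alkene.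

Step 8
Reactants: 11 (3S,4R,5R)-3-allyl-3-(2,2-dimethoxy-3-oxobutyl)-5-(3,4-dimethoxyphenyl)-4-methyldihydrofuran-2(3H)-one
Product: 14 (2R,3R,3aR)-3a-allyl-2-(3,4-dimethoxyphenyl)-5-methoxy-3-methyl-3,3a-dihydro-1-benzofuran-6(2H)-one, via hydroxy diketone 12 (not isolated), via ketal vinylogous ester 13 (not isolated)
Conditions: LiN(SiMe3)2 (2.5 equiv), THF, −78 to 0 °C; AcOH quench; then camphor-10-sulfonic acid (10 mol%), PhMe, 4 Å molecular sieves, 60 °C
Reagents that add atoms: none
Why: LiN(SiMe3)2 can enolise only C7 (C5 is a ketal carbon and C3a is quaternary), and this enolate adds to the lactone carbonyl C7a in an intramolecular Claisen condensation, the tetrahedral intermediate expelling the benzylic alkoxide O1 and the 1,3-diketone being held as its diketonate 12, which makes the C7–C7a bond formation irreversible. Under camphorsulfonic acid O1–H adds back to the C7a carbonyl and water is lost to give the vinylogous ester 13, and the C5 ketal then ionises and loses a C4 proton to give the C4=C5 enol ether of 14. The closest known reaction types are the Dieckmann-type closure of δ-keto esters to cyclohexane-1,3-diones, the cyclodehydration of 2-(2-hydroxyalkyl)cyclohexane-1,3-diones to furan-fused vinylogous esters, and the acid-induced conversion of α-keto dimethyl ketals into α-methoxy enones. Ring A closes by 6-exo-trig attack of the enolate carbon C7 on C7a, and ring B re-closes by 5-exo-trig attack of O1 on the C7a ketone followed by dehydration. No stereocentre is created: C2 and C3 are not enolisable and the quaternary C3a cannot epimerise, so the configuration from steps 1 and 6 is carried through, and the C4=C5 geometry is fixed by ring A. The selectivities needed are return of O1 to C7a and not to C6 (five- against seven-membered ring) and elimination toward C4 (the only proton-bearing neighbour of C5), both secured by the substrate, and the acid stage is kept mild because 14 is prone to acid-induced allyl migration.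

Step 9
Reactants: 14 (2R,3R,3aR)-3a-allyl-2-(3,4-dimethoxyphenyl)-5-methoxy-3-methyl-3,3a-dihydro-1-benzofuran-6(2H)-one
Product: 15 (2R,3R,5S)-5-allyl-2-(3,4-dimethoxyphenyl)-5-methoxy-3-methyl-2,3-dihydro-1-benzofuran-6(5H)-one
Conditions: degassed PhMe, 2,6-di-tert-butyl-4-methylphenol (trace), 120 °C, sealed tube; stopped when 14 is consumed
Reagents that add atoms: none
Why: Thermal Cope rearrangement of the 1,5-diene CH2=CH–CH2–C3a–C4=C5 is suprafacial within ring A, so the allyl group should arrive on the face of C5 that it occupied at C3a (trans to the C3 methyl, giving 5S), with relief of the crowded ring-fusion centre and formation of the linearly conjugated dienone as driving force.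

**Compound list**

1 | 3,4-dimethoxybenzaldehyde (veratraldehyde) | O=Cc1ccc(OC)c(OC)c1 | starting material
2 | (E)-crotylboronic acid pinacol ester | C/C=C/CB1OC(C)(C)C(C)(C)O1 | starting material
3 | (1R,2R)-1-(3,4-dimethoxyphenyl)-2-methylbut-3-en-1-ol | O[C@@H](c1ccc(OC)c(OC)c1)[C@@H](C=C)C | intermediate
4 | (1R,2R)-1-(3,4-dimethoxyphenyl)-2-methylbutane-1,4-diol | O[C@@H](c1ccc(OC)c(OC)c1)[C@@H](CCO)C | intermediate
5 | (4R,5R)-5-(3,4-dimethoxyphenyl)-4-methyldihydrofuran-2(3H)-one | O1[C@@H](c2ccc(OC)c(OC)c2)[C@@H](CC1=O)C | intermediate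
6 | 3,3-dimethoxybutan-2-one | CC(=O)C(C)(OC)OC | starting material
7 | 3-methoxybut-3-en-2-one | CC(=O)C(=C)OC | intermediate
8 | tert-butyl{[(4R,5R)-5-(3,4-dimethoxyphenyl)-4-methyl-4,5-dihydrofuran-2-yl]oxy}dimethylsilane (silyl ketene acetal) | O1[C@@H](c2ccc(OC)c(OC)c2)[C@@H](C=C1O[Si](C)(C)C(C)(C)C)C | intermediate
9 | (3R,4R,5R)-3-[3-(tert-butyldimethylsilyloxy)-2-methoxybut-2-en-1-yl]-5-(3,4-dimethoxyphenyl)-4-methyldihydrofuran-2(3H)-one (enol ether E/Z mixture; C3 shown as the expected major epimer) | O1[C@@H](c2ccc(OC)c(OC)c2)[C@H](C)[C@@H](CC(OC)=C(C)O[Si](C)(C)C(C)(C)C)C1=O | intermediate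
10 | (3S,4R,5R)-3-allyl-3-[3-(tert-butyldimethylsilyloxy)-2-methoxybut-2-en-1-yl]-5-(3,4-dimethoxyphenyl)-4-methyldihydrofuran-2(3H)-one (enol ether E/Z mixture) | O1[C@@H](c2ccc(OC)c(OC)c2)[C@H](C)[C@](CC=C)(CC(OC)=C(C)O[Si](C)(C)C(C)(C)C)C1=O | intermediate
11 | (3S,4R,5R)-3-allyl-3-(2,2-dimethoxy-3-oxobutyl)-5-(3,4-dimethoxyphenyl)-4-methyldihydrofuran-2(3H)-one | O1[C@@H](c2ccc(OC)c(OC)c2)[C@H](C)[C@](CC=C)(CC(OC)(OC)C(C)=O)C1=O | intermediate
12 | (6S)-6-allyl-6-[(1R,2R)-1-(3,4-dimethoxyphenyl)-1-hydroxypropan-2-yl]-4,4-dimethoxycyclohexane-1,3-dione (hydroxy diketone) | O[C@@H](c1ccc(OC)c(OC)c1)[C@H](C)[C@]1(CC=C)CC(OC)(OC)C(=O)CC1=O | intermediate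
13 | (2R,3R,3aS)-3a-allyl-2-(3,4-dimethoxyphenyl)-5,5-dimethoxy-3-methyl-3,3a,4,5-tetrahydro-1-benzofuran-6(2H)-one (ketal vinylogous ester) | O1[C@@H](c3ccc(OC)c(OC)c3)[C@H](C)[C@]2(CC=C)CC(OC)(OC)C(=O)C=C12 | intermediate
14 | (2R,3R,3aR)-3a-allyl-2-(3,4-dimethoxyphenyl)-5-methoxy-3-methyl-3,3a-dihydro-1-benzofuran-6(2H)-one | O1[C@@H](c3ccc(OC)c(OC)c3)[C@H](C)[C@]2(CC=C)C=C(OC)C(=O)C=C12 | intermediate
15 | (2R,3R,5S)-5-allyl-2-(3,4-dimethoxyphenyl)-5-methoxy-3-methyl-2,3-dihydro-1-benzofuran-6(5H)-one | C=CC[C@]1(OC)C=C2C(=CC1=O)O[C@@H](c1ccc(OC)c(OC)c1)[C@@H]2C | target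

**Step count and risks**

Total step count: 9 (steps 1 to 9; step 4 prepares the Michael acceptor).
Longest linear sequence: 8 steps (1, 2, 3, 5, 6, 7, 8, 9).

Steps most likely to fail:

1. Step 8. The Claisen closure itself is well precedented; the weak point is the acid stage. Acid-induced allyl migration with aromatisation of the cross-conjugated dienone, or exchange of the free hydroxyl into the C5 ketal, may compete with loss of methanol.
   Fallback (ketal-free, setting out from 10 and returning at 14): aqueous HCl in THF hydrolyses the enol silyl ether of 10 to the α-methoxy ketone (3S,4R,5R)-3-allyl-5-(3,4-dimethoxyphenyl)-3-(2-methoxy-3-oxobutyl)-4-methyldihydrofuran-2(3H)-one F1 (both epimers at the methoxy carbon). LiN(SiMe3)2 followed by brief treatment with camphor-10-sulfonic acid at room temperature closes ring A as in step 8, through the hydroxy diketone F2, to the 4,5-dihydro vinylogous ester F3; no ketal has to be ionised. Deprotonation at C5 with LiN(iPr)2 (the only acidic position left) and PhSeBr gives the selenide F4. H2O2 with pyridine at 0 °C gives the selenoxide F5, whose syn-elimination can only take a C4 hydrogen and should deliver 14 under neutral conditions.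

2. Step 9. The thermal window may be narrow: a further [3,3] shift of the allyl group from C5 to the C6 oxygen would aromatise ring A, and a competing shift from C3a to C7 would do the same after enolisation.
   Fallback (direct allylation at C5, setting out from 9 and returning at 15): aqueous HCl in THF converts 9 into the ketone (3R,4R,5R)-5-(3,4-dimethoxyphenyl)-3-(2-methoxy-3-oxobutyl)-4-methyldihydrofuran-2(3H)-one F6. LiN(SiMe3)2 (3 equiv) and then camphor-10-sulfonic acid give, through the hydroxy diketone F7, the bicyclic vinylogous ester F8, which carries hydrogen at C3a. Its C5 lithium enolate (LiN(iPr)2, −78 °C) is allylated with allyl acetate, [Pd(allyl)Cl]2 and a chiral trans-1,2-diaminocyclohexane-derived bis(2-diphenylphosphinobenzamide) ligand, both enantiomers of which would be screened, to give the 5-allyl compound F9 after separation from its C5 epimer. tBuMe2SiOTf and Et3N give the extended silyl dienol ether F10, and Saegusa–Ito oxidation with Pd(OAc)2 in MeCN introduces the C3a=C4 double bond to give 15. The C3a centre of F8 and F9 is destroyed at the end and needs no control.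

3. Step 7. Bromination of the electron-rich arene or bromomethoxylation of the allyl group may compete, and the α-bromo ether may solvolyse sluggishly next to the carbonyl group.
   Fallback (oxygen-atom transfer in place of halogen, setting out from 10 and returning at 11): dimethyldioxirane in acetone at −78 °C epoxidises only the enediol diether; Rubottom-type silyl migration gives the α-methoxy-α-silyloxy ketone F11. Methanol with pyridinium p-toluenesulfonate exchanges the silyloxy group for methoxy and gives 11.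

**Further compounds**

F1 | step 8 | (3S,4R,5R)-3-allyl-5-(3,4-dimethoxyphenyl)-3-(2-methoxy-3-oxobutyl)-4-methyldihydrofuran-2(3H)-one (epimers at the methoxy carbon) | O1[C@@H](c2ccc(OC)c(OC)c2)[C@H](C)[C@](CC=C)(CC(OC)C(C)=O)C1=O
F2 | step 8 | (6S)-6-allyl-6-[(1R,2R)-1-(3,4-dimethoxyphenyl)-1-hydroxypropan-2-yl]-4-methoxycyclohexane-1,3-dione (C4 epimers) | O[C@@H](c1ccc(OC)c(OC)c1)[C@H](C)[C@]1(CC=C)CC(OC)C(=O)CC1=O
F3 | step 8 | (2R,3R,3aS)-3a-allyl-2-(3,4-dimethoxyphenyl)-5-methoxy-3-methyl-3,3a,4,5-tetrahydro-1-benzofuran-6(2H)-one (C5 epimers) | O1[C@@H](c3ccc(OC)c(OC)c3)[C@H](C)[C@]2(CC=C)CC(OC)C(=O)C=C12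
F4 | step 8 | (2R,3R,3aS)-3a-allyl-2-(3,4-dimethoxyphenyl)-5-methoxy-3-methyl-5-(phenylselanyl)-3,3a,4,5-tetrahydro-1-benzofuran-6(2H)-one (C5 epimers) | O1[C@@H](c3ccc(OC)c(OC)c3)[C@H](C)[C@]2(CC=C)CC(OC)([Se]c4ccccc4)C(=O)C=C12
F5 | step 8 | selenoxide of F4 | O1[C@@H](c3ccc(OC)c(OC)c3)[C@H](C)[C@]2(CC=C)CC(OC)([Se](=O)c4ccccc4)C(=O)C=C12
F6 | step 9 | (3R,4R,5R)-5-(3,4-dimethoxyphenyl)-3-(2-methoxy-3-oxobutyl)-4-methyldihydrofuran-2(3H)-one (epimers at the methoxy carbon) | O1[C@@H](c2ccc(OC)c(OC)c2)[C@H](C)[C@@H](CC(OC)C(C)=O)C1=O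
F7 | step 9 | (6R)-6-[(1R,2R)-1-(3,4-dimethoxyphenyl)-1-hydroxypropan-2-yl]-4-methoxycyclohexane-1,3-dione (C4 epimers) | O[C@@H](c1ccc(OC)c(OC)c1)[C@H](C)[C@H]1CC(OC)C(=O)CC1=O
F8 | step 9 | (2R,3R,3aR)-2-(3,4-dimethoxyphenyl)-5-methoxy-3-methyl-3,3a,4,5-tetrahydro-1-benzofuran-6(2H)-one (C5 epimers) | O1[C@@H](c3ccc(OC)c(OC)c3)[C@H](C)[C@H]2CC(OC)C(=O)C=C12
F9 | step 9 | (2R,3R,3aR,5S)-5-allyl-2-(3,4-dimethoxyphenyl)-5-methoxy-3-methyl-3,3a,4,5-tetrahydro-1-benzofuran-6(2H)-one | C=CC[C@]1(OC)C[C@H]2C(=CC1=O)O[C@@H](c1ccc(OC)c(OC)c1)[C@@H]2C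
F10 | step 9 | tert-butyl{[(2R,3R,5S)-5-allyl-2-(3,4-dimethoxyphenyl)-5-methoxy-3-methyl-2,3,4,5-tetrahydro-1-benzofuran-6-yl]oxy}dimethylsilane | C=CC[C@]1(OC)CC2=C(C=C1O[Si](C)(C)C(C)(C)C)O[C@@H](c1ccc(OC)c(OC)c1)[C@@H]2C
F11 | step 7 | (3S,4R,5R)-3-allyl-3-[2-(tert-butyldimethylsilyloxy)-2-methoxy-3-oxobutyl]-5-(3,4-dimethoxyphenyl)-4-methyldihydrofuran-2(3H)-one (epimers at the ketal carbon) | O1[C@@H](c2ccc(OC)c(OC)c2)[C@H](C)[C@](CC=C)(CC(OC)(O[Si](C)(C)C(C)(C)C)C(C)=O)C1=O
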